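**Plan**

- Retrosynthesis: the five aryl ethers are unmasked last. Flavone unit 1 (the 5,7-dihydroxychromone on chromene C6) is cut at its C2–aryl bond. Flavone unit 2 (the apigenin joined through its C8 to chromene C8) is cut at C4–C4a and O1–C2. The biaryl bond between chromene C8 and ring A of unit 2 is cut last.
- Forward: the chromene ring comes first (propargyl Claisen cascade), then the biaryl bond at the iodide (Negishi), then the pyranone ring of unit 2 (thermal annulation with an aroylacetate). The remaining bromide is then used to attach a preformed chromone at its C2 (oxidative boron-Heck), and a global dealkylation finishes the route.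
- Enabling feature: ring A of unit 2 comes from a 2-aryl-5-methoxyresorcinol with a mirror plane through the aryl-bearing carbon (future C8) and the methoxy-bearing carbon (future C5). Its two free ring carbons and its two hydroxyls are therefore pairwise equivalent, and the methyl ether blocks the only other ring closure.
- Stereochemistry: the target has no stereocentre; the cis ring alkene of the chromene is fixed by the electrocyclisation that closes that ring.

Key step: step 6

Remark: the biaryl axis (three small ortho substituents) is taken as freely rotating, so no axial configuration is set, and ketoester 13 is taken as a catalogue compound.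

**Route**

Step 1
Reactants: 1 4-bromo-2-iodophenol; 2 3-chloro-3-methylbut-1-yne
Product: 3 4-bromo-2-iodo-1-[(2-methylbut-3-yn-2-yl)oxy]benzene
Conditions: K2CO3, KI (cat.), CuI (cat.), acetone, 56 °C
Reagents that add atoms: none
Why: Copper-assisted O-propargylation of a phenoxide with a tertiary propargyl chloride is the standard entry to aryl 1,1-dimethylpropargyl ethers, and the acidic halophenol is a good nucleophile under these mild conditions, which leave both carbon–halogen bonds alone.

Step 2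
Reactants: 3 4-bromo-2-iodo-1-[(2-methylbut-3-yn-2-yl)oxy]benzene
Product: 6 6-bromo-8-iodo-2,2-dimethyl-2H-chromene, via allenylphenol 4 (not isolated), via quinone methide 5 (not isolated)
Conditions: PhNEt2, 190 °C
Reagents that add atoms: none
Why: Aromatic propargyl Claisen rearrangement, in which the [3,3] shift goes to the only free ortho carbon, enolisation gives 4, a 1,5-hydrogen shift gives 5 and an oxa-6π electrocyclisation closes the 2,2-dimethylchromene, with bromide and iodide inert at this temperature.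

Step 3
Reactants: 7 5-methoxybenzene-1,3-diol
Product: 8 1-methoxy-3,5-bis(methoxymethoxy)benzene
Conditions: NaH (2.4 equiv), MOMCl (2.4 equiv), DMF, 0 °C to rt
Reagents that add atoms: chloromethyl methyl ether, COCCl
Why: Williamson-type acetalisation of both phenoxides installs two chelating groups that protect the hydroxyls and direct the metalation of the next step.

Step 4
Reactants: 8 1-methoxy-3,5-bis(methoxymethoxy)benzene; 6 6-bromo-8-iodo-2,2-dimethyl-2H-chromene
Product: 11 6-bromo-8-[4-methoxy-2,6-bis(methoxymethoxy)phenyl]-2,2-dimethyl-2H-chromene, via aryllithium 9 (not isolated), via arylzinc chloride 10 (not isolated)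
Conditions: n-BuLi, THF, 0 °C; ZnCl2, 0 °C to rt; then 6, Pd(PPh3)4 (5 mol %), THF, 55 °C
Reagents that add atoms: none
Why: Directed ortho-metalation at the carbon flanked by the two chelating acetal oxygens, transmetalation to zinc and Negishi coupling, in which zerovalent palladium inserts into the C–I bond much faster than into the C–Br bond, so the bromide is kept for later.

Step 5
Reactants: 11 6-bromo-8-[4-methoxy-2,6-bis(methoxymethoxy)phenyl]-2,2-dimethyl-2H-chromene
Product: 12 2-(6-bromo-2,2-dimethyl-2H-chromen-8-yl)-5-methoxybenzene-1,3-diol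
Conditions: 3 M aq. HCl, MeOH, 50 °C
Reagents that add atoms: none
Why: Acid-catalysed acetal methanolysis frees both hydroxyls, and dilute protic acid is a standard deprotection in the presence of 2,2-dimethylchromenes because any ring-opened cation simply re-closes.

Step 6
Reactants: 12 2-(6-bromo-2,2-dimethyl-2H-chromen-8-yl)-5-methoxybenzene-1,3-diol; 13 ethyl 3-[4-(benzyloxy)phenyl]-3-oxopropanoate
Product: 16 2-[4-(benzyloxy)phenyl]-8-(6-bromo-2,2-dimethyl-2H-chromen-8-yl)-7-hydroxy-5-methoxy-4H-chromen-4-one, via aroylketene 14 (not isolated), via diketone 15 (not isolated)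
Conditions: 13 (2 equiv), Ph2O, 245 °C, Ar, EtOH and H2O distilled off
Reagents that add atoms: none
Why: Mentzer pyrone synthesis, in which ketoester 13 loses ethanol above about 200 °C to give aroylketene 14, which C-acylates the phloroglucinol-like ring of 12 at one of its two mirror-related free carbons (directly or by O-acylation and acyl shift) to give diketone 15 and so forms the C4–C4a bond. The hydroxyl ortho to the new acyl group then attacks the aryl ketone in a 6-exo-trig closure, and loss of water forms the O1–C2 bond and the pyranone ring. The closest known reaction type is the acid-free thermal condensation of phloroglucinol and its C-substituted or O-monomethylated derivatives with aroylacetates to 5,7-dioxygenated flavones, of which this 2-aryl case is a more hindered member. No stereocentre is created. The step needs 8-linkage over 6-linkage and chromone over coumarin: the mirror plane of 12 makes both acylation sites identical and places the methyl ether, which cannot cyclise, on one side of the acyl group, so only the hydroxyl beside the biaryl bond can become O1, while the absence of acid disfavours the Pechmann mode. The chromene, the aryl bromide and the benzyl ether should survive because chromenes of this type are themselves formed near 200 °C, and a modest excess of 13 limits a second annulation on the far less nucleophilic product.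

Step 7
Reactants: 16 2-[4-(benzyloxy)phenyl]-8-(6-bromo-2,2-dimethyl-2H-chromen-8-yl)-7-hydroxy-5-methoxy-4H-chromen-4-one
Product: 17 7-(benzyloxy)-2-[4-(benzyloxy)phenyl]-8-(6-bromo-2,2-dimethyl-2H-chromen-8-yl)-5-methoxy-4H-chromen-4-one
Conditions: BnBr, K2CO3, DMF, 50 °C
Reagents that add atoms: benzyl bromide, BrCc1ccccc1
Why: Williamson etherification of the acidic 7-hydroxyl (a vinylogous carboxylic acid) masks the last free phenol before the palladium steps.

Step 8
Reactants: 17 7-(benzyloxy)-2-[4-(benzyloxy)phenyl]-8-(6-bromo-2,2-dimethyl-2H-chromen-8-yl)-5-methoxy-4H-chromen-4-one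
Product: 18 7-(benzyloxy)-2-[4-(benzyloxy)phenyl]-8-[2,2-dimethyl-6-(4,4,5,5-tetramethyl-1,3,2-dioxaborolan-2-yl)-2H-chromen-8-yl]-5-methoxy-4H-chromen-4-one
Conditions: B2pin2, PdCl2(dppf) (5 mol %), KOAc, 1,4-dioxane, 90 °C
Reagents that add atoms: bis(pinacolato)diboron, CC1(C)OB(OC1(C)C)B1OC(C)(C)C(C)(C)O1
Why: Miyaura borylation of an aryl bromide flanked by two C–H positions is unhindered, and the ethers, the chromone and the chromene alkene are inert to zerovalent palladium with acetate as base.

Step 9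
Reactants: 19 1-(2,4,6-trihydroxyphenyl)ethan-1-one
Product: 20 1-[2,4-bis(benzyloxy)-6-hydroxyphenyl]ethan-1-one
Conditions: BnBr (2.1 equiv), K2CO3, DMF, rt
Reagents that add atoms: benzyl bromide, BrCc1ccccc1
Why: Selective Williamson etherification, in which one hydroxyl stays hydrogen-bonded to the ketone and is much less nucleophilic, so two equivalents of benzyl bromide alkylate the other two.

Step 10
Reactants: 20 1-[2,4-bis(benzyloxy)-6-hydroxyphenyl]ethan-1-one
Product: 22 5,7-bis(benzyloxy)-4H-chromen-4-one, via enaminone 21 (not isolated)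
Conditions: Me2NCH(OMe)2, toluene, 100 °C; then aq. HCl, CH2Cl2, 40 °C
Reagents that add atoms: N,N-dimethylformamide dimethyl acetal, COC(OC)N(C)C
Why: Enaminone formation at the acetyl methyl followed by acid-promoted addition of the ortho hydroxyl and loss of dimethylamine is the standard chromone synthesis from 2-hydroxyacetophenones.

Step 11
Reactants: 18 7-(benzyloxy)-2-[4-(benzyloxy)phenyl]-8-[2,2-dimethyl-6-(4,4,5,5-tetramethyl-1,3,2-dioxaborolan-2-yl)-2H-chromen-8-yl]-5-methoxy-4H-chromen-4-one; 22 5,7-bis(benzyloxy)-4H-chromen-4-one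
Product: 23 7-(benzyloxy)-8-{6-[5,7-bis(benzyloxy)-4-oxo-4H-chromen-2-yl]-2,2-dimethyl-2H-chromen-8-yl}-2-[4-(benzyloxy)phenyl]-5-methoxy-4H-chromen-4-one
Conditions: 22 (2.5 equiv), Pd(O2CCF3)2 (10 mol %), 5-nitro-1,10-phenanthroline (20 mol %), O2 (1 atm), DMF, 80 °C
Reagents that add atoms: none
Why: Oxidative boron-Heck reaction, known for the direct C2 arylation of chromones with arylboron reagents, in which the aryl group is transferred from boron to divalent palladium, adds to C2 of the chromone with palladium at C3 as its enolate, and β-hydride elimination after enolate epimerisation followed by reoxidation with O2 gives the 2-arylchromone.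

Step 12
Reactants: 23 7-(benzyloxy)-8-{6-[5,7-bis(benzyloxy)-4-oxo-4H-chromen-2-yl]-2,2-dimethyl-2H-chromen-8-yl}-2-[4-(benzyloxy)phenyl]-5-methoxy-4H-chromen-4-one
Product: 24 8-[6-(5,7-dihydroxy-4-oxo-4H-chromen-2-yl)-2,2-dimethyl-2H-chromen-8-yl]-5,7-dihydroxy-2-(4-hydroxyphenyl)-4H-chromen-4-one
Conditions: BCl3 (12 equiv), C6HMe5 (15 equiv), CH2Cl2, −78 °C, then 0 °C; MeOH quench
Reagents that add atoms: none
Why: Lewis-acid ether cleavage with a cation scavenger, in which pentamethylbenzene traps each benzyl cation by Friedel–Crafts benzylation so the four benzyl ethers fall at low temperature without benzylating the electron-rich rings or the chromene, and the methyl ether peri to the carbonyl is cleaved through its six-membered boron chelate on warming to 0 °C.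

**Compound list**

1 | 4-bromo-2-iodophenol | Oc1ccc(Br)cc1I | starting material
2 | 3-chloro-3-methylbut-1-yne | CC(C)(Cl)C#C | starting material
3 | 4-bromo-2-iodo-1-[(2-methylbut-3-yn-2-yl)oxy]benzene | CC(C)(C#C)Oc1ccc(Br)cc1I | intermediate
4 | 4-bromo-2-iodo-6-(3-methylbuta-1,2-dien-1-yl)phenol | CC(C)=C=Cc1cc(Br)cc(I)c1O | intermediate
5 | (6Z)-4-bromo-2-iodo-6-(3-methylbut-2-en-1-ylidene)cyclohexa-2,4-dien-1-one | CC(C)=C/C=C1/C=C(Br)C=C(I)C1=O | intermediate
6 | 6-bromo-8-iodo-2,2-dimethyl-2H-chromene | CC1(C)C=Cc2cc(Br)cc(I)c2O1 | intermediate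
7 | 5-methoxybenzene-1,3-diol | COc1cc(O)cc(O)c1 | starting material
8 | 1-methoxy-3,5-bis(methoxymethoxy)benzene | COCOc1cc(OC)cc(OCOC)c1 | intermediate
9 | [4-methoxy-2,6-bis(methoxymethoxy)phenyl]lithium | [Li]c1c(OCOC)cc(OC)cc1OCOC | intermediate
10 | chloro[4-methoxy-2,6-bis(methoxymethoxy)phenyl]zinc | Cl[Zn]c1c(OCOC)cc(OC)cc1OCOC | intermediate
11 | 6-bromo-8-[4-methoxy-2,6-bis(methoxymethoxy)phenyl]-2,2-dimethyl-2H-chromene | COCOc1cc(OC)cc(OCOC)c1-c1cc(Br)cc2C=CC(C)(C)Oc12 | intermediate
12 | 2-(6-bromo-2,2-dimethyl-2H-chromen-8-yl)-5-methoxybenzene-1,3-diol | COc1cc(O)c(-c2cc(Br)cc3C=CC(C)(C)Oc23)c(O)c1 | intermediate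
13 | ethyl 3-[4-(benzyloxy)phenyl]-3-oxopropanoate | CCOC(=O)CC(=O)c1ccc(OCc2ccccc2)cc1 | starting material
14 | 3-[4-(benzyloxy)phenyl]-3-oxoprop-1-en-1-one | O=C=CC(=O)c1ccc(OCc2ccccc2)cc1 | intermediate
15 | 1-[4-(benzyloxy)phenyl]-3-[3-(6-bromo-2,2-dimethyl-2H-chromen-8-yl)-2,4-dihydroxy-6-methoxyphenyl]propane-1,3-dione | COc1cc(O)c(-c2cc(Br)cc3C=CC(C)(C)Oc23)c(O)c1C(=O)CC(=O)c1ccc(OCc2ccccc2)cc1 | intermediate
16 | 2-[4-(benzyloxy)phenyl]-8-(6-bromo-2,2-dimethyl-2H-chromen-8-yl)-7-hydroxy-5-methoxy-4H-chromen-4-one | CC1(C)C=Cc2cc(Br)cc(-c3c(O)cc(OC)c4c(=O)cc(-c5ccc(OCc6ccccc6)cc5)oc34)c2O1 | intermediate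
17 | 7-(benzyloxy)-2-[4-(benzyloxy)phenyl]-8-(6-bromo-2,2-dimethyl-2H-chromen-8-yl)-5-methoxy-4H-chromen-4-one | CC1(C)C=Cc2cc(Br)cc(-c3c(OCc4ccccc4)cc(OC)c4c(=O)cc(-c5ccc(OCc6ccccc6)cc5)oc34)c2O1 | intermediate
18 | 7-(benzyloxy)-2-[4-(benzyloxy)phenyl]-8-[2,2-dimethyl-6-(4,4,5,5-tetramethyl-1,3,2-dioxaborolan-2-yl)-2H-chromen-8-yl]-5-methoxy-4H-chromen-4-one | CC1(C)C=Cc2cc(B3OC(C)(C)C(C)(C)O3)cc(-c3c(OCc4ccccc4)cc(OC)c4c(=O)cc(-c5ccc(OCc6ccccc6)cc5)oc34)c2O1 | intermediate
19 | 1-(2,4,6-trihydroxyphenyl)ethan-1-one | CC(=O)c1c(O)cc(O)cc1O | starting material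
20 | 1-[2,4-bis(benzyloxy)-6-hydroxyphenyl]ethan-1-one | CC(=O)c1c(O)cc(OCc2ccccc2)cc1OCc1ccccc1 | intermediate
21 | (2E)-1-[2,4-bis(benzyloxy)-6-hydroxyphenyl]-3-(dimethylamino)prop-2-en-1-one | CN(C)/C=C/C(=O)c1c(O)cc(OCc2ccccc2)cc1OCc1ccccc1 | intermediate
22 | 5,7-bis(benzyloxy)-4H-chromen-4-one | O=c1ccoc2cc(OCc3ccccc3)cc(OCc3ccccc3)c12 | intermediate
23 | 7-(benzyloxy)-8-{6-[5,7-bis(benzyloxy)-4-oxo-4H-chromen-2-yl]-2,2-dimethyl-2H-chromen-8-yl}-2-[4-(benzyloxy)phenyl]-5-methoxy-4H-chromen-4-one | CC1(C)C=Cc2cc(-c3cc(=O)c4c(OCc5ccccc5)cc(OCc5ccccc5)cc4o3)cc(-c3c(OCc4ccccc4)cc(OC)c4c(=O)cc(-c5ccc(OCc6ccccc6)cc5)oc34)c2O1 | intermediate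
24 | 8-[6-(5,7-dihydroxy-4-oxo-4H-chromen-2-yl)-2,2-dimethyl-2H-chromen-8-yl]-5,7-dihydroxy-2-(4-hydroxyphenyl)-4H-chromen-4-one | CC1(C)C=Cc2cc(-c3cc(=O)c4c(O)cc(O)cc4o3)cc(-c3c(O)cc(O)c4c(=O)cc(-c5ccc(O)cc5)oc34)c2O1 | target

**Count**

Total steps: 12. Longest linear sequence: 9 steps (steps 1, 2, 4, 5, 6, 7, 8, 11 and 12, from 4-bromo-2-iodophenol).

**Steps most likely to fail**

Step 6. The ortho aryl group may slow C-acylation of ring A, so that the aroylketene is lost to self-condensation or to an O-acylation that never shifts to carbon, and the longer heating then degrades the chromene. The fallback builds the same pyranone stepwise through a chalcone, with the same symmetry argument fixing the regiochemistry. It sets out from 12: Friedel–Crafts acetylation (Ac2O, BF3·OEt2, EtOAc, 0 °C to rt) at one of the two equivalent free carbons should give 1-[3-(6-bromo-2,2-dimethyl-2H-chromen-8-yl)-2,4-dihydroxy-6-methoxyphenyl]ethan-1-one F1. Benzylation of its non-chelated hydroxyl (BnBr, K2CO3, acetone) should give 1-[4-(benzyloxy)-3-(6-bromo-2,2-dimethyl-2H-chromen-8-yl)-2-hydroxy-6-methoxyphenyl]ethan-1-one F2. Claisen–Schmidt condensation with 4-(benzyloxy)benzaldehyde (KOH, EtOH) should give (2E)-1-[4-(benzyloxy)-3-(6-bromo-2,2-dimethyl-2H-chromen-8-yl)-2-hydroxy-6-methoxyphenyl]-3-[4-(benzyloxy)phenyl]prop-2-en-1-one F3. Oxidative cyclisation (I2 cat., DMSO, 130 °C), in which only the hydroxyl beside the biaryl bond can close, returns to the route at 17, so step 7 is no longer needed.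

Step 11. Transfer of the aryl group from the pinacol boronate to divalent palladium may be slow, so that oxidative homocoupling and protodeboronation of 18, or arylation of the chromene alkene, outrun addition to the chromone. The fallback builds flavone unit 1 by the chalcone route instead and sets out from bromide 17, bypassing steps 8 and 10. Palladium-catalysed formylation (CO 1 atm, HCO2Na, PdCl2(PPh3)2, DMF, 100 °C) should give 8-{7-(benzyloxy)-2-[4-(benzyloxy)phenyl]-5-methoxy-4-oxo-4H-chromen-8-yl}-2,2-dimethyl-2H-chromene-6-carbaldehyde F4. Claisen–Schmidt condensation with ketone 20 (KOH, EtOH/THF, rt) should give (2E)-3-(8-{7-(benzyloxy)-2-[4-(benzyloxy)phenyl]-5-methoxy-4-oxo-4H-chromen-8-yl}-2,2-dimethyl-2H-chromen-6-yl)-1-[2,4-bis(benzyloxy)-6-hydroxyphenyl]prop-2-en-1-one F5. Oxidative cyclisation (I2 cat., DMSO, 130 °C) returns to the route at 23.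

Step 12. While the chelated methyl ether is being cleaved at 0 °C, BCl3 may ionise the tertiary allylic C–O bond of the chromene, leading to ring opening, chloride capture or HCl addition to the styrene-type alkene. The fallback separates the two kinds of ether so that the chromene meets BCl3 only at −78 °C. It sets out from 23: MgI2·OEt2 (toluene/Et2O, 80 °C) should remove only the two ethers peri to a carbonyl (the 5-benzyl and the 5-methyl group) by chelation-directed attack of iodide at carbon, giving 7-(benzyloxy)-8-{6-[7-(benzyloxy)-5-hydroxy-4-oxo-4H-chromen-2-yl]-2,2-dimethyl-2H-chromen-8-yl}-2-[4-(benzyloxy)phenyl]-5-hydroxy-4H-chromen-4-one F6. BCl3 and C6HMe5 in CH2Cl2, held at −78 °C throughout, should then cleave the three remaining benzyl ethers and return to the route at 24.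

**Further compounds**

F1 | step 6 | 1-[3-(6-bromo-2,2-dimethyl-2H-chromen-8-yl)-2,4-dihydroxy-6-methoxyphenyl]ethan-1-one | COc1cc(O)c(-c2cc(Br)cc3C=CC(C)(C)Oc23)c(O)c1C(C)=O
F2 | step 6 | 1-[4-(benzyloxy)-3-(6-bromo-2,2-dimethyl-2H-chromen-8-yl)-2-hydroxy-6-methoxyphenyl]ethan-1-one | COc1cc(OCc2ccccc2)c(-c2cc(Br)cc3C=CC(C)(C)Oc23)c(O)c1C(C)=O
F3 | step 6 | (2E)-1-[4-(benzyloxy)-3-(6-bromo-2,2-dimethyl-2H-chromen-8-yl)-2-hydroxy-6-methoxyphenyl]-3-[4-(benzyloxy)phenyl]prop-2-en-1-one | COc1cc(OCc2ccccc2)c(-c2cc(Br)cc3C=CC(C)(C)Oc23)c(O)c1C(=O)/C=C/c1ccc(OCc2ccccc2)cc1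
F4 | step 11 | 8-{7-(benzyloxy)-2-[4-(benzyloxy)phenyl]-5-methoxy-4-oxo-4H-chromen-8-yl}-2,2-dimethyl-2H-chromene-6-carbaldehyde | CC1(C)C=Cc2cc(C=O)cc(-c3c(OCc4ccccc4)cc(OC)c4c(=O)cc(-c5ccc(OCc6ccccc6)cc5)oc34)c2O1
F5 | step 11 | (2E)-3-(8-{7-(benzyloxy)-2-[4-(benzyloxy)phenyl]-5-methoxy-4-oxo-4H-chromen-8-yl}-2,2-dimethyl-2H-chromen-6-yl)-1-[2,4-bis(benzyloxy)-6-hydroxyphenyl]prop-2-en-1-one | CC1(C)C=Cc2cc(/C=C/C(=O)c3c(O)cc(OCc4ccccc4)cc3OCc3ccccc3)cc(-c3c(OCc4ccccc4)cc(OC)c4c(=O)cc(-c5ccc(OCc6ccccc6)cc5)oc34)c2O1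
F6 | step 12 | 7-(benzyloxy)-8-{6-[7-(benzyloxy)-5-hydroxy-4-oxo-4H-chromen-2-yl]-2,2-dimethyl-2H-chromen-8-yl}-2-[4-(benzyloxy)phenyl]-5-hydroxy-4H-chromen-4-one | CC1(C)C=Cc2cc(-c3cc(=O)c4c(O)cc(OCc5ccccc5)cc4o3)cc(-c3c(OCc4ccccc4)cc(O)c4c(=O)cc(-c5ccc(OCc6ccccc6)cc5)oc34)c2O1
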